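A closed, stirred vessel is charged with substrate and capture agent. The flasks differ in temperature history, and the species wanted is intermediate A, the second link of the chain from substrate to intermediate B.

    substrate → intermediate A (k1 = 0.014 min⁻¹, Ea1 = 76.0 kJ mol⁻¹)
    intermediate A → intermediate B (k2 = 0.0084 min⁻¹, Ea2 = 83.0 kJ mol⁻¹)
    intermediate B → target (k3 = 6.5 × 10⁻⁴ min⁻¹, Ea3 = 91.0 kJ mol⁻¹)
    intermediate B + capture agent → trapped intermediate (k4 = 0.069 M⁻¹ min⁻¹, Ea4 = 51.0 kJ mol⁻¹)
    target → over-reaction product (k5 = 0.0014 min⁻¹, Ea5 = 91.0 kJ mol⁻¹)
    substrate + intermediate A → side product (k6 = 0.043 M⁻¹ min⁻¹, Ea6 = 67.0 kJ mol⁻¹)
    (constants at 0 °C)

| flask | substrate | capture agent | temperature | time | remark |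
|---|---|---|---|---|---|
| south-east | 20 mM | 20.0 mM | −25 °C | 30 h |  |
| west | 20 mM | 20.0 mM |  | 30 h | at −25 °C until 20 h, from then on at 0 °C |
| north-west | 20 mM | 20.0 mM | 0 °C | 30 h |  |

- percent here means substrate units held: one side product counts as two
- the list of constants is for 0 °C, to be carried to other temperatures by the activation energies

- the best flask by amount of intermediate A, in percent of the substrate charged; "all alike" if 1.5 percentage points covers them all (south-east / west / north-west / all alike)
- amount of intermediate A at the end, in percent of the substrate charged, south-east
- amount of intermediate A at the end, in percent of the substrate charged, west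
- amount of intermediate A at the end, in percent of the substrate charged, north-west

1. Cold constants. From 0 °C down to −25 °C, step 1 slows by a factor of 29. The logarithm of such a factor scales with activation energy, so step 2 slows by 39.7. The cold constants are 4.81 × 10⁻⁴ min⁻¹ for step 1 and 2.11 × 10⁻⁴ min⁻¹ for step 2.

2. The count. In south-east, the constant of step 2 times the time gives 0.381. This product, added over the temperature stages, is the turnover count of intermediate A: the number of its mean lifetimes a flask has passed through.

3. First instants, south-east. The flask holds no intermediate A, so step 1 runs unopposed. Once intermediate A appears, the side step acts on it as a pseudo-first-order loss of 4.40 × 10⁻⁵ min⁻¹ while substrate stands near its charge. That is slower than step 2, so this reckoning sets the side step aside.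

4. Middle, south-east. Intermediate A climbs until making equals loss. For steps 1 and 2 taken as a plain chain, that happens at a turnover count of 0.645.

5. End, south-east. The count of 0.381 is lower than this peak count, so intermediate A is still climbing. The chain formula gives 46.9%, before any side loss.

6. The warm flasks. West reaches 5.29, nearly all of it after the change. Carrying the chain through both stages leaves 1.12% in west. North-west reaches 15.1, which leaves <0.001%. South-east therefore should hold the most intermediate A: its count stands below the peak count, west and north-west have passed beyond that peak count, and the hand figure for south-east is higher than those for the other two.

7. The forecast. It names south-east, with 45.4% in south-east, 1.03% in west and <0.001% in north-west, on the ground that “intermediate A builds up at −25 °C and is destroyed once a flask sits at 0 °C”. Its south-east figure is lower than the hand figure, since it takes a side-reaction correction that the hand figure does not.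

8. The simulation. It gives south-east as the best flask, with 45.4% in south-east, 1.06% in west and 0% in north-west, so the forecast stands within its tolerance.

South-east ends with intermediate A as its largest holding, and intermediate A is still made 1.90 times faster than it is used up at 30.0 h. The same flask left until 2.0 d reaches a turnover count of 0.609, still lower than the peak count of 0.645. The chain formula there gives 52.4%. That longer flask holds 23.9% substrate and 4.10% side product, and its intermediate A reads 50.1%, higher than the 45.4% of south-east.

(The numbers stand for no real mixture, and the outcome is calculated.)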